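**Missing L.** L goes missing.

in all of them: L 0.050 M

| flask | X | remark | time |
|---|---|---|---|
| green | 0.050 M | run made earlier |  |
| ochre | 0.16 M | run made earlier |  |
| Thursday's | 0.0600 M |  | 20 min |
| Saturday's | 0.125 M |  | 20 min |
| Tuesday's | 0.200 M |  | 20 min |

- green (time / min: J / %, Q / %, L / %): 4.00: 12, 29, 49; 8.00: 29, 33, 34; 10.0: 28, 28, 26; 15.0: 30, 30, 23
- ochre (time / min: J / %, Q / %, L / %): 1.00: 20, 31, 43; 2.50: 56, 22, 13; 6.00: 84, 10, 5; 15.0: 95, 0, 0

(readings scatter by 2 percentage points)

- final J, as a percentage of the L charged, for each flask in turn (Thursday's, Saturday's, Tuesday's)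

In the last ochre row, L, Q and J leave 5.00% of the L charge unaccounted for, with 3.20 of X charged per L. In the last green row they leave 17.0%, with 1.00. The products are 0.160 for ochre and 0.170 for green. I call this the loss product: the missing share of the L charge times the X charged per L.

**First doubt.** Each reading behind ochre's small share scatters by 2 percentage points, so the match may be luck. Still, it has a plain reading: at any moment L divides between X and an unseen route, and X's part grows with X if the unseen route doesn't. I therefore take the missing share as the loss product over the X charged per L.

**Excess X.** Saturday's flask has 2.50 of X per L and Tuesday's has 4.00, so with ochre's product J should reach 93.6% and 96.0%. But Saturday's spare X, 0.500 per L, is less than ochre's 1.20, so some Q may linger there, and I treat Saturday's figure as high.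

**Scarce X.** Thursday's flask has 1.20 of X per L, less than the 2 that turning every L into J takes, so X is the limiting reagent there. Green's product, the nearer one, gives a missing share of 14.2%. My objection is that X's part shrinks as X is spent, so this share may be low. Green's last row reads 90.0% of its X in Q and J, counting two X in each J. Applying that to Thursday's flask and taking green's L of 23% gives J of 45.2%, which is high if more X leaves less L.

**The check.** Mine are 45.2%, 93.6% and 96.0%; the forecast differs, with 40%, 95% and 98%, and says “a small unseen loss may exist, most noticeable when X is scarce”. The flasks give J of 43.3%, 90.6% and 95.9%.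

    L + X → Q + E (k = 5.60 M⁻¹ min⁻¹)
    L + X → Z + E (k = 0.460 M⁻¹ min⁻¹)
    X + Q → J + E (k = 6.80 M⁻¹ min⁻¹)
    X + Z → J + E (k = 9.80 M⁻¹ min⁻¹)
    L + E → D (k = 1.00 M⁻¹ min⁻¹)
    X → G (k = 0.00800 min⁻¹)

At 20.0 min in Thursday's flask, with 2.1% of its X left, the step from L + X to Q + E uses L at 0.15 of the rate at which L + E uses it, and D stands at 19.0%, up from 12.0% at 10.0 min. Counting D and Z at 20.0 min as the missing share, the loss product is 0.163 in Tuesday's flask, 0.200 in Saturday's and 0.245 in Thursday's.

(The readings are calculated with made-up constants; scatter was added.)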